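Locants: azulene numbering for the bicycle (C1 = quaternary carbon, C3a and C8a = ring fusion, C4 = CMe2, C8 = C=CH2). Ring A = cyclopentane, ring B = cycloheptane, ring C = lactone, Cα = side-chain CH.
Cuts: C8=CH2 (back to a C8 ketone). C3a–C4 of ring B is cut by a retro-Cope that re-closes C6–C8 to a cyclopropane (C6, C7, C8, with OMe as helper on C8). Further cuts: the cyclopropane CH2 (C7), C8–C8a, C1–Cα, and the ester C–O between the ring A carbinol and the lactone acid.
Feature used: in ring B the sp2 carbon C8 sits on fusion carbon C8a, the CMe2 carbon C4 sits on fusion carbon C3a, and exactly three CH2 groups (C5–C7) lie between. Ring B is therefore a saturated cyclohepta-1,4-diene (C8=C8a, C5=C6), the Cope product of a 1-(cyclopent-1-enyl)-2-(2-methylprop-1-enyl)cyclopropane.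
Forward: ring C (from (S)-epichlorohydrin) and ring A (bought) are joined as an ester and an Ireland–Claisen shift makes C1–Cα. The side chain is then finished, the dienyl ether arm and a temporary cyclopropane are added, and ring B closes last.
Stereochemistry: the lactone carbon comes from 4. The carbinol of 3 comes from CBS reduction and is relayed to C1 and Cα in the Claisen step. Cyclopropane C8 is set by substrate-controlled Simmons–Smith reaction and relayed to C3a by the boat Cope (both C6 epimers converge). C8a is set by equilibrating protonation.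

Key step: step 15

Remark on the chemistry: CIP descriptors of unchanged centres switch along the route because substituent priorities change, and the SMILES show the constant spatial arrangement. Compounds 17–20 are carried as E/Z mixtures and 21 as its two C6 epimers, because step 15 should funnel them into one product.

Step 1
Reactants: 1 3-methylcyclopent-2-en-1-one
Product: 2 2-iodo-3-methylcyclopent-2-en-1-one
Conditions: I2, pyridine/CH2Cl2 (1:1), 0 °C to rt
Reagents that add atoms: iodine, II
Why: α-Iodination of a cyclic enone (conjugate addition of pyridine, iodination of the enolate, elimination) is standard for this substrate class and puts the halide on the carbon that becomes C8a.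

Step 2
Reactants: 2 2-iodo-3-methylcyclopent-2-en-1-one
Product: 3 (1S)-2-iodo-3-methylcyclopent-2-en-1-ol
Conditions: (R)-2-methyl-CBS-oxazaborolidine (10 mol %), BH3·THF, THF, −20 °C; MeOH, H2O
Reagents that add atoms: none
Why: In this Corey–Bakshi–Shibata reduction the iodoalkenyl arm acts as the large group, so the (R)-oxazaborolidine should give the (S)-carbinol that later controls C1.

Step 3
Reactants: 4 (S)-epichlorohydrin; 5 diethyl malonate
Product: 6 ethyl (1R,5S)-2-oxo-3-oxabicyclo[3.1.0]hexane-1-carboxylate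
Conditions: NaOEt, EtOH, reflux
Reagents that add atoms: none
Why: In this known tandem alkylation–cyclopropanation–lactonisation the malonate opens the epoxide at CH2, the alkoxide closes a new epoxide on CH2Cl, and 3-exo-tet attack of the malonate carbanion inverts the stereocentre before lactonisation, so the configuration of 4 is relayed cleanly to C5 of 6.

Step 4
Reactants: 6 ethyl (1R,5S)-2-oxo-3-oxabicyclo[3.1.0]hexane-1-carboxylate
Product: 7 ethyl (4S)-2-oxo-4-(prop-2-en-1-yl)oxolane-3-carboxylate (C3 epimers)
Conditions: CH2=CHMgBr, CuI (20 mol %), THF, −40 to −20 °C; then 1 M HCl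
Reagents that add atoms: vinylmagnesium bromide, C=C[Mg]Br
Why: Copper-catalysed homoconjugate (SN2-type) opening of the doubly activated cyclopropane at its unsubstituted CH2 is a strain-driven reaction well known for this bicycle with alkyl Grignard reagents and leaves the stereocentre untouched.

Step 5
Reactants: 7 ethyl (4S)-2-oxo-4-(prop-2-en-1-yl)oxolane-3-carboxylate
Product: 8 (4S)-4-(prop-2-en-1-yl)oxolan-2-one
Conditions: LiCl, DMSO/H2O, 140 °C
Reagents that add atoms: none
Why: Krapcho dealkoxycarbonylation removes the activating ester under neutral conditions and erases the stereorandom C3 centre.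

Step 6
Reactants: 8 (4S)-4-(prop-2-en-1-yl)oxolan-2-one
Product: 9 2-[(3S)-5-oxooxolan-3-yl]acetic acid
Conditions: RuCl3·xH2O (2 mol %), NaIO4, MeCN/EtOAc/H2O, 0 °C to rt
Reagents that add atoms: sodium periodate, [Na+].[O-]I(=O)(=O)=O; water, O
Why: RuO4-catalysed oxidative cleavage turns the terminal alkene into the acid with one carbon fewer, and the mild medium matters because ring opening of 9 would pass through achiral 3-(hydroxymethyl)glutaric acid.

Step 7
Reactants: 3 (1S)-2-iodo-3-methylcyclopent-2-en-1-ol; 9 2-[(3S)-5-oxooxolan-3-yl]acetic acid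
Product: 10 (1S)-2-iodo-3-methylcyclopent-2-en-1-yl 2-[(3R)-5-oxooxolan-3-yl]acetate
Conditions: EDC·HCl, DMAP, CH2Cl2, 0 °C to rt
Reagents that add atoms: none
Why: Steglich-type carbodiimide esterification joins the two fragments without touching either stereocentre.

Step 8
Reactants: 10 (1S)-2-iodo-3-methylcyclopent-2-en-1-yl 2-[(3R)-5-oxooxolan-3-yl]acetate
Product: 13 (2R)-2-[(1S)-2-iodo-1-methylcyclopent-2-en-1-yl]-2-[(3R)-5-oxooxolan-3-yl]acetic acid, via bis(silyl ketene acetal) 11 (not isolated), via rearranged silyl ester 12 (not isolated)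
Conditions: LDA (2.5 equiv), THF/DMPU (4:1), −78 °C; Me3SiCl (3 equiv), −78 to 45 °C; then 1 M HCl
Reagents that add atoms: chlorotrimethylsilane, C[Si](C)(C)Cl (its silyl groups stay only in 11 and 12)
Why: In this Ireland–Claisen rearrangement excess base silylates both ester and lactone (only the allyl ketene acetal can rearrange, the lactone one is hydrolysed on work-up), the suprafacial [3,3] shift carries the C–O configuration of 3 to quaternary C1, and the (Z)-ketene acetal formed in THF/DMPU should react through the chair (a boat would eclipse OSiMe3 with iodine) and so set Cα.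

Step 9
Reactants: 13 (2R)-2-[(1S)-2-iodo-1-methylcyclopent-2-en-1-yl]-2-[(3R)-5-oxooxolan-3-yl]acetic acid
Product: 14 (4R)-4-{(1R)-2-hydroxy-1-[(1S)-2-iodo-1-methylcyclopent-2-en-1-yl]ethyl}oxolan-2-one
Conditions: BH3·THF, THF, 0 °C; MeOH, H2O
Reagents that add atoms: none
Why: Borane reduces a free carboxylic acid (through the acyloxyborane) much faster than a lactone or an iodoalkene.

Step 10
Reactants: 14 (4R)-4-{(1R)-2-hydroxy-1-[(1S)-2-iodo-1-methylcyclopent-2-en-1-yl]ethyl}oxolan-2-one
Product: 15 (2R)-2-[(1S)-2-iodo-1-methylcyclopent-2-en-1-yl]-2-[(3R)-5-oxooxolan-3-yl]ethyl acetate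
Conditions: Ac2O, pyridine, DMAP (cat.), CH2Cl2, rt
Reagents that add atoms: acetic anhydride, CC(=O)OC(C)=O
Why: Standard DMAP-catalysed acetylation caps the primary alcohol before it can translactonise.

Step 11
Reactants: 16 3-methylbut-2-enal
Product: 17 1-methoxy-4-methylpenta-1,3-diene (E/Z mixture)
Conditions: MeOCH2PPh3Cl, KOt-Bu, THF, 0 °C
Reagents that add atoms: (methoxymethyl)triphenylphosphonium chloride, COC[P+](c1ccccc1)(c1ccccc1)c1ccccc1.[Cl-]
Why: Wittig methoxymethylenation of an enal gives the 1-methoxydiene, and the E/Z mixture is acceptable because both isomers should converge in step 15.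

Step 12
Reactants: 17 1-methoxy-4-methylpenta-1,3-diene
Product: 19 tributyl(1-methoxy-4-methylpenta-1,3-dien-1-yl)stannane (E/Z mixture), via 1-lithio dienyl ether 18 (not isolated)
Conditions: t-BuLi, THF, −78 to −30 °C; Bu3SnCl, −78 °C to rt
Reagents that add atoms: tributyltin chloride, CCCC[Sn](Cl)(CCCC)CCCC; tert-butyllithium, [Li]C(C)(C)C (lithium stays only in 18)
Why: α-Deprotonation of a 1-methoxy-1,3-diene at the oxygen-bearing vinylic carbon followed by a stannyl quench is established metalated-enol-ether chemistry and keeps the alkene geometry.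

Step 13
Reactants: 15 (2R)-2-[(1S)-2-iodo-1-methylcyclopent-2-en-1-yl]-2-[(3R)-5-oxooxolan-3-yl]ethyl acetate; 19 tributyl(1-methoxy-4-methylpenta-1,3-dien-1-yl)stannane
Product: 20 (2R)-2-[(1S)-2-(1-methoxy-4-methylpenta-1,3-dien-1-yl)-1-methylcyclopent-2-en-1-yl]-2-[(3R)-5-oxooxolan-3-yl]ethyl acetate (E/Z mixture at the enol ether)
Conditions: Pd2(dba)3 (5 mol %), AsPh3, CuI (20 mol %), NMP, 50 °C
Reagents that add atoms: none
Why: Stille coupling of an alkenyl iodide with an α-alkoxyalkenylstannane (copper co-catalysis for the hindered partners) forms C8–C8a under neutral conditions that spare lactone and acetate.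

Step 14
Reactants: 20 (2R)-2-[(1S)-2-(1-methoxy-4-methylpenta-1,3-dien-1-yl)-1-methylcyclopent-2-en-1-yl]-2-[(3R)-5-oxooxolan-3-yl]ethyl acetate
Product: 21 (2R)-2-{(1S)-2-[(1R)-1-methoxy-2-(2-methylprop-1-en-1-yl)cyclopropyl]-1-methylcyclopent-2-en-1-yl}-2-[(3R)-5-oxooxolan-3-yl]ethyl acetate (cis and trans epimers at the isobutenyl carbon, future C6)
Conditions: Et2Zn, CH2I2, CH2Cl2, −20 to 0 °C; pyridine, then aq. NaHCO3
Reagents that add atoms: diiodomethane, ICI
Why: In this Furukawa-modified Simmons–Smith cyclopropanation the electrophilic zinc carbenoid selects the enol ether alkene over the two trisubstituted alkenes (as in the monocyclopropanation of dienol ethers), and because the dienyl arm turns to the C1-methyl face of the twisted diene the CH2 should arrive on the side away from the quaternary carbon and its side chain, setting future C8 as (R).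

Step 15
Reactants: 21 (2R)-2-{(1S)-2-[(1R)-1-methoxy-2-(2-methylprop-1-en-1-yl)cyclopropyl]-1-methylcyclopent-2-en-1-yl}-2-[(3R)-5-oxooxolan-3-yl]ethyl acetate (both epimers)
Product: 23 (2R)-2-[(1S,3aS)-8-methoxy-1,4,4-trimethyl-1,2,3,3a,4,7-hexahydroazulen-1-yl]-2-[(3R)-5-oxooxolan-3-yl]ethyl acetate, via cis-divinylcyclopropane 22 (not isolated)
Conditions: mesitylene, BHT (cat.), base-washed glassware, 165 °C
Reagents that add atoms: none
Why: The cis isomer 22 folds both alkenes over the three-membered ring and undergoes a concerted [3,3] shift through a boat transition state in which C3a–C4 forms while the strained, donor-substituted C6–C8 bond breaks, giving the C8=C8a enol ether and the Z C5=C6 alkene, whereas the trans isomer in 21 first epimerises at C6 by reversible homolysis of that same bond (alkoxyallyl/dimethylallyl 1,3-diradical) and then drains through 22. The closest known reaction type is the divinylcyclopropane–cycloheptadiene rearrangement, which has been used to build hydroazulenes from 1-(cyclopent-1-enyl)-2-vinylcyclopropanes, tolerates an isobutenyl terminus that ends as a ring CMe2 group, and is known to accept trans isomers at higher temperature. Ring B closes by a pericyclic three-to-seven-membered ring expansion (suprafacial on both π bonds) driven by release of cyclopropane strain, so no exo/endo competition arises. The only new stereocentre, C3a, is controlled by cyclopropane carbon C8: with the (R) configuration the boat can bring C4 only to the ring A face that carries the C1 methyl group, which leaves C3a–H syn to the side chain as in the target. The step needs periselectivity and retention at C8 during the C6 epimerisation; the first is secured because the vinylcyclopropane–cyclopentene shift needs far higher temperature and the O-methyl group offers no hydrogen for a retro-ene opening, the second because the light C6 terminus (H, isobutenyl) should rotate much more easily than the fully substituted C8 terminus. The one inward-pointing methyl group on C4 raises the barrier, which is why 165 °C and not room temperature is planned.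

Step 16
Reactants: 23 (2R)-2-[(1S,3aS)-8-methoxy-1,4,4-trimethyl-1,2,3,3a,4,7-hexahydroazulen-1-yl]-2-[(3R)-5-oxooxolan-3-yl]ethyl acetate
Product: 25 (2R)-2-[(1S,3aR,8aR)-1,4,4-trimethyl-8-oxodecahydroazulen-1-yl]-2-[(3R)-5-oxooxolan-3-yl]ethyl acetate, via saturated enol ether 24 (not isolated)
Conditions: H2 (1 atm), Pd/C, EtOAc, rt; filter; 1 M HCl, THF, rt to 40 °C
Reagents that add atoms: water, O
Why: Heterogeneous hydrogenation saturates only the disubstituted C5=C6 alkene (the tetrasubstituted enol ether is inert), and acid hydrolysis of the enol ether then protonates C8a reversibly, so the cis-fused ketone, which is reached from the convex face and keeps C8 anti to the bulky C1 side chain, should be favoured both kinetically and at equilibrium.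

Step 17
Reactants: 25 (2R)-2-[(1S,3aR,8aR)-1,4,4-trimethyl-8-oxodecahydroazulen-1-yl]-2-[(3R)-5-oxooxolan-3-yl]ethyl acetate
Product: 26 (2R)-2-[(1R,3aR,8aS)-1,4,4-trimethyl-8-methylidenedecahydroazulen-1-yl]-2-[(3R)-5-oxooxolan-3-yl]ethyl acetate (target)
Conditions: Zn, CH2Br2, TiCl4 (reagent pre-formed in THF, −40 to 5 °C), CH2Cl2, 0 °C to rt
Reagents that add atoms: dibromomethane, BrCBr
Why: Takai–Lombardo methylenation (gem-dizinc/titanium reagent) is non-basic and ketone-selective, so it should convert the hindered, epimerisable C8 ketone into the exocyclic methylene without touching C8a, the lactone or the acetate.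

Compound list
1 | 3-methylcyclopent-2-en-1-one | CC1=CC(=O)CC1 | starting material
2 | 2-iodo-3-methylcyclopent-2-en-1-one | CC1=C(I)C(=O)CC1 | intermediate
3 | (1S)-2-iodo-3-methylcyclopent-2-en-1-ol | O[C@H]1CCC(C)=C1I | intermediate
4 | (S)-epichlorohydrin, (2S)-2-(chloromethyl)oxirane | ClC[C@@H]1CO1 | starting material
5 | diethyl malonate | CCOC(=O)CC(=O)OCC | starting material
6 | ethyl (1R,5S)-2-oxo-3-oxabicyclo[3.1.0]hexane-1-carboxylate | CCOC(=O)[C@@]12C[C@@H]1COC2=O | intermediate
7 | ethyl (4S)-2-oxo-4-(prop-2-en-1-yl)oxolane-3-carboxylate (C3 epimers) | C=CC[C@@H]1COC(=O)C1C(=O)OCC | intermediate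
8 | (4S)-4-(prop-2-en-1-yl)oxolan-2-one | C=CC[C@@H]1COC(=O)C1 | intermediate
9 | 2-[(3S)-5-oxooxolan-3-yl]acetic acid | OC(=O)C[C@@H]1COC(=O)C1 | intermediate
10 | (1S)-2-iodo-3-methylcyclopent-2-en-1-yl 2-[(3R)-5-oxooxolan-3-yl]acetate | O=C(C[C@@H]1COC(=O)C1)O[C@H]2CCC(C)=C2I | intermediate
11 | bis(silyl ketene acetal) of 10: (Z)-O-trimethylsilyl ketene acetal of the allyl ester, lactone as its 2-(trimethylsilyloxy)-4,5-dihydrofuran | C[Si](C)(C)O/C(O[C@H]1CCC(C)=C1I)=C\[C@@H]2COC(O[Si](C)(C)C)=C2 | intermediate
12 | trimethylsilyl ester of 13 with the lactone still as its silyl ketene acetal | C[Si](C)(C)OC(=O)[C@H]([C@@H]1COC(O[Si](C)(C)C)=C1)[C@]2(C)CCC=C2I | intermediate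
13 | (2R)-2-[(1S)-2-iodo-1-methylcyclopent-2-en-1-yl]-2-[(3R)-5-oxooxolan-3-yl]acetic acid | OC(=O)[C@H]([C@@H]1COC(=O)C1)[C@]2(C)CCC=C2I | intermediate
14 | (4R)-4-{(1R)-2-hydroxy-1-[(1S)-2-iodo-1-methylcyclopent-2-en-1-yl]ethyl}oxolan-2-one | OC[C@H]([C@@H]1COC(=O)C1)[C@]2(C)CCC=C2I | intermediate
15 | (2R)-2-[(1S)-2-iodo-1-methylcyclopent-2-en-1-yl]-2-[(3R)-5-oxooxolan-3-yl]ethyl acetate | CC(=O)OC[C@H]([C@@H]1COC(=O)C1)[C@]2(C)CCC=C2I | intermediate
16 | 3-methylbut-2-enal | CC(C)=CC=O | starting material
17 | 1-methoxy-4-methylpenta-1,3-diene (E/Z mixture) | COC=CC=C(C)C | intermediate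
18 | (1-methoxy-4-methylpenta-1,3-dien-1-yl)lithium | [Li]C(OC)=CC=C(C)C | intermediate
19 | tributyl(1-methoxy-4-methylpenta-1,3-dien-1-yl)stannane (E/Z mixture) | CCCC[Sn](CCCC)(CCCC)C(OC)=CC=C(C)C | intermediate
20 | (2R)-2-[(1S)-2-(1-methoxy-4-methylpenta-1,3-dien-1-yl)-1-methylcyclopent-2-en-1-yl]-2-[(3R)-5-oxooxolan-3-yl]ethyl acetate (E/Z mixture) | CC(=O)OC[C@H]([C@@H]1COC(=O)C1)[C@]2(C)CCC=C2C(OC)=CC=C(C)C | intermediate
21 | (2R)-2-{(1S)-2-[(1R)-1-methoxy-2-(2-methylprop-1-en-1-yl)cyclopropyl]-1-methylcyclopent-2-en-1-yl}-2-[(3R)-5-oxooxolan-3-yl]ethyl acetate (both epimers at the isobutenyl carbon) | CC(=O)OC[C@H]([C@@H]1COC(=O)C1)[C@]2(C)CCC=C2[C@@]3(OC)CC3C=C(C)C | intermediate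
22 | cis isomer: (2R)-2-{(1S)-2-[(1R,2S)-1-methoxy-2-(2-methylprop-1-en-1-yl)cyclopropyl]-1-methylcyclopent-2-en-1-yl}-2-[(3R)-5-oxooxolan-3-yl]ethyl acetate | CC(=O)OC[C@H]([C@@H]1COC(=O)C1)[C@]2(C)CCC=C2[C@@]3(OC)C[C@H]3C=C(C)C | intermediate
23 | (2R)-2-[(1S,3aS)-8-methoxy-1,4,4-trimethyl-1,2,3,3a,4,7-hexahydroazulen-1-yl]-2-[(3R)-5-oxooxolan-3-yl]ethyl acetate | CC(=O)OC[C@H]([C@@H]1COC(=O)C1)[C@]2(C)CC[C@@H]3C2=C(OC)CC=CC3(C)C | intermediate
24 | (2R)-2-[(1S,3aS)-8-methoxy-1,4,4-trimethyl-1,2,3,3a,4,5,6,7-octahydroazulen-1-yl]-2-[(3R)-5-oxooxolan-3-yl]ethyl acetate | CC(=O)OC[C@H]([C@@H]1COC(=O)C1)[C@]2(C)CC[C@@H]3C2=C(OC)CCCC3(C)C | intermediate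
25 | (2R)-2-[(1S,3aR,8aR)-1,4,4-trimethyl-8-oxodecahydroazulen-1-yl]-2-[(3R)-5-oxooxolan-3-yl]ethyl acetate | CC(=O)OC[C@H]([C@@H]1COC(=O)C1)[C@]2(C)CC[C@@H]3[C@H]2C(=O)CCCC3(C)C | intermediate
26 | (2R)-2-[(1R,3aR,8aS)-1,4,4-trimethyl-8-methylidenedecahydroazulen-1-yl]-2-[(3R)-5-oxooxolan-3-yl]ethyl acetate | C=C1CCCC(C)(C)[C@@H]2CC[C@@](C)([C@H](COC(C)=O)[C@@H]3COC(=O)C3)[C@H]12 | target

Total step count: 17. Longest linear sequence: 13 steps (steps 3–10, then 13–17).

Steps most likely to fail

Step 8. The lactone enolate may be C-silylated or may condense. Control of the ketene acetal geometry may suffer beside a second enolate, and leakage from the chair to the boat transition state would erode the Cα configuration. The fallback sets out from 3 and comes back at 15. It removes the second enolisable carbonyl and builds ring C afterwards.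
- Alcohol 3 would be esterified (EDC·HCl, DMAP) with commercial 2-(furan-3-yl)acetic acid to the furylacetate ester F1, whose only acidic site is the ester CH2.
- Ireland–Claisen rearrangement (LDA, THF, Me3SiCl) would give the furyl acid F2, borane reduction the furyl alcohol F3, and acetylation the furyl acetate F4.
- Photooxygenation of the 3-substituted furan (O2, rose bengal, i-Pr2NEt, CH2Cl2, −78 °C, visible light) would give the hydroxybutenolide F5, and NaBH4 the butenolide F6.
- A ligand-controlled copper hydride conjugate reduction (Cu(OAc)2, the suitable antipode of p-tol-BINAP, PMHS, t-BuOH, toluene) would then set the lactone stereocentre and deliver 15.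

Step 14. The carbenoid may attack the isobutenyl alkene or add twice, facial selectivity at future C8 may be poor, and zinc iodide may open the alkoxycyclopropane. The fallback sets out from 15 and comes back at 25. It replaces CH2 transfer by a catalyst-controlled donor/acceptor carbene transfer to a bought diene.
- Iodide 15 would be coupled with tert-butyl diazoacetate (Pd(PPh3)4, Et3N, Bu4NBr, MeCN, rt) to the vinyldiazoacetate F7.
- Decomposition of F7 with the antipode of Rh2(DOSP)4 that reinforces the required sense, in the presence of excess 4-methylpenta-1,3-diene, should cyclopropanate only the monosubstituted alkene and give the cis-divinylcyclopropane ester F8.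
- On warming, F8 should rearrange to the cycloheptadiene ester F9.
- Hydrogenation of the disubstituted alkene (RhCl(PPh3)3, H2) would give the saturated enoate F10, and CF3CO2H the enoic acid F11.
- Curtius rearrangement (DPPA, Et3N, toluene, 80 °C) followed by hydrolysis with aqueous HCl would give ketone 25.

Step 15. The inward methyl group and the crowded C8a region may raise the barrier so far that decomposition overtakes rearrangement. Rotation at C8 in the diradical manifold would also scramble the centre that controls C3a. The fallback sets out from 15 and comes back at 25. It closes the same C3a–C4 bond by a radical conjugate addition instead of a pericyclic step.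
- Zinc insertion into commercial 5-bromo-2-methylpent-2-ene would give (4-methylpent-3-en-1-yl)zinc bromide F12.
- Carbonylative Negishi coupling of F12 with 15 (CO 1 atm, Pd(PPh3)4, THF) would give the dienone F13.
- Hydrogen-atom transfer to the trisubstituted alkene (Fe(acac)3, PhSiH3, EtOH, 60 °C) would generate the tertiary C4 radical.
- A 7-endo Giese addition of this radical to the enone β-carbon C3a, followed by protonation of the enolate, would lead to 25.

Further compounds
F1 | step 8 | (1S)-2-iodo-3-methylcyclopent-2-en-1-yl 2-(furan-3-yl)acetate | O=C(Cc1ccoc1)O[C@H]2CCC(C)=C2I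
F2 | step 8 | 2-(furan-3-yl)-2-(2-iodo-1-methylcyclopent-2-en-1-yl)acetic acid (Cα and C1 as in 13) | OC(=O)[C@H](c1ccoc1)[C@]2(C)CCC=C2I
F3 | step 8 | 2-(furan-3-yl)-2-(2-iodo-1-methylcyclopent-2-en-1-yl)ethanol (Cα and C1 as in 14) | OC[C@H](c1ccoc1)[C@]2(C)CCC=C2I
F4 | step 8 | 2-(furan-3-yl)-2-(2-iodo-1-methylcyclopent-2-en-1-yl)ethyl acetate (Cα and C1 as in 15) | CC(=O)OC[C@H](c1ccoc1)[C@]2(C)CCC=C2I
F5 | step 8 | 2-(2-hydroxy-5-oxo-2,5-dihydrofuran-3-yl)-2-(2-iodo-1-methylcyclopent-2-en-1-yl)ethyl acetate (lactol epimers) | CC(=O)OC[C@H](C1=CC(=O)OC1O)[C@]2(C)CCC=C2I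
F6 | step 8 | 2-(2-iodo-1-methylcyclopent-2-en-1-yl)-2-(5-oxo-2,5-dihydrofuran-3-yl)ethyl acetate | CC(=O)OC[C@H](C1=CC(=O)OC1)[C@]2(C)CCC=C2I
F7 | step 14 | tert-butyl 2-diazo-2-(cyclopentenyl)acetate derived from 15 | CC(=O)OC[C@H]([C@@H]1COC(=O)C1)[C@]2(C)CCC=C2C(=[N+]=[N-])C(=O)OC(C)(C)C
F8 | step 14 | tert-butyl (1R,2S)-1-(cyclopentenyl)-2-(2-methylprop-1-en-1-yl)cyclopropane-1-carboxylate derived from F7 | CC(=O)OC[C@H]([C@@H]1COC(=O)C1)[C@]2(C)CCC=C2[C@@]3(C(=O)OC(C)(C)C)C[C@H]3C=C(C)C
F9 | step 14 | tert-butyl 1,2,3,3a,4,7-hexahydroazulene-8-carboxylate analogue of 23 | CC(=O)OC[C@H]([C@@H]1COC(=O)C1)[C@]2(C)CC[C@@H]3C2=C(C(=O)OC(C)(C)C)CC=CC3(C)C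
F10 | step 14 | tert-butyl 1,2,3,3a,4,5,6,7-octahydroazulene-8-carboxylate analogue of 24 | CC(=O)OC[C@H]([C@@H]1COC(=O)C1)[C@]2(C)CC[C@@H]3C2=C(C(=O)OC(C)(C)C)CCCC3(C)C
F11 | step 14 | 1,2,3,3a,4,5,6,7-octahydroazulene-8-carboxylic acid from F10 | CC(=O)OC[C@H]([C@@H]1COC(=O)C1)[C@]2(C)CC[C@@H]3C2=C(C(=O)O)CCCC3(C)C
F12 | step 15 | (4-methylpent-3-en-1-yl)zinc bromide | CC(C)=CCC[Zn]Br
F13 | step 15 | (2R)-2-[(1S)-1-methyl-2-(5-methylhex-4-enoyl)cyclopent-2-en-1-yl]-2-[(3R)-5-oxooxolan-3-yl]ethyl acetate | CC(=O)OC[C@H]([C@@H]1COC(=O)C1)[C@]2(C)CCC=C2C(=O)CCC=C(C)C
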